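## The problem

Compound 20 is a cyclobutane in which every ring carbon is a stereocentre. C1 and C3 carry 2,4-dihydroxybenzoyl groups, C2 and C4 carry phenyl groups, and every pair of neighbours is trans (r-1,t-2,c-3,t-4), so the two aroyl groups are cis to each other and so are the two phenyl groups. A mirror plane through C1 and C3 makes the molecule achiral, so only relative configuration has to be set. C1 and C3 are alpha to ketones and can be equilibrated to this all-trans arrangement, which should be the most stable one because all four groups can sit pseudo-equatorial. C2 and C4 have no such handle, so the cis relation of the phenyl groups must come directly from the bond-forming event. The four phenols are acidic and easily oxidised and the aryl ketones are electrophilic and enolisable, so carbanion and organolithium chemistry requires masked phenols and late introduction of the ketones. Every ring bond joins an acyl-bearing carbon to an aryl-bearing carbon, a donor–acceptor pattern that invites ring opening by strong Lewis acids or hot nucleophiles. The enabling feature is that C1 lies between the two phenyl-bearing carbons: C2–C3–C4 is a symmetric 1,3-diphenylpropane-1,3-diyl unit with two benzylic ends that can be made electrophilic, C1 can be a malonate carbon that is alkylated twice, and C3 can carry an arylmethyl group as a masked aroyl group so that no acidic C–H lies between the electrophilic carbons.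

## Retrosynthesis

**20 from 19.** The four phenolic O–H bonds are traced back to O–methyl bonds in the tetramethyl ether 19. Methyl ethers are preferred to benzyl or acetal groups because they survive a titanium Lewis acid, hydride, hot sodium enolates, Krapcho conditions, an aryllithium and a quinone oxidant. They also keep the arene electron-rich enough for the benzylic oxidation. The forward step must cleave four aryl ethers without opening the ring; the ethers ortho to the ketones are helped by chelation.

**19 from 17.** The C3 aroyl carbonyl is traced back to a methylene group, giving the benzyl ketone 17. This is preferred to carrying a carbonyl on C3 through the ring construction, which would put an acidic hydrogen between the two leaving groups and invite elimination. It also avoids a second acyl-transfer sequence. The forward step must oxidise one CH2 next to a 2,4-dimethoxyphenyl ring in the presence of a deactivated aroyl ring and of ring C–H bonds next to plain phenyl groups.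

**17 from 14 and 16, and back to 11.** The aryl–carbonyl bond at C1 is cut to the Weinreb amide 14 and the aryllithium 16, which comes from bromide 15. A Friedel–Crafts acylation is the neighbouring option, but it would also attack the electron-rich benzyl ring of the substrate. Amide 14 comes from ester 13, and 13 from the geminal diester 11 by loss of one ester group. The C1 stereocentre thereby disappears, to be set later by equilibration.

**11 from 8 and 9 (key disconnection).** The C1–C2 and C1–C4 bonds are cut together, giving the meso cyclic sulfate 8 and dimethyl malonate 9. The cut uses the symmetry of the target, since both bonds form by the same reaction at equivalent benzylic carbons. A stepwise [2+2] union or a cut at C3 would create the non-correctable centres C2 and C4 without a stereospecific link to a precursor. The ring and two stereocentres vanish, leaving an acyclic-type meso triad and a commodity nucleophile. The forward step needs two substitutions with inversion, the second a four-membered ring closure, to outrun elimination and ionisation.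

**8 from 6 and 4.** The two S–O bonds are cut to the meso syn,syn diol 6. A cyclic sulfate is preferred to a bis-sulfonate or dihalide because the first displacement leaves a poorer, anionic leaving group. Intermolecular over-alkylation is thus suppressed and the second displacement becomes intramolecular. The sulfate is reached through the cyclic sulfite and oxidation at sulfur; a sulfuryl halide would risk chlorinating the dimethoxyphenyl ring. Diol 6 is traced to diketone 4 by cutting the two carbinol C–H bonds. The forward reduction has to place both hydroxyl groups syn to each other and to the benzyl group.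

**4 from 1 and 2.** The bond between the central carbon of the diketone and the benzylic carbon is cut by way of the benzylidene diketone 3. Condensation of dibenzoylmethane 1 with 2,4-dimethoxybenzaldehyde 2 and saturation of the C=C bond is preferred to alkylation with a 2,4-dimethoxybenzyl halide. Such halides are unstable and would also give O-alkylation and dialkylation. Both starting materials are commercial.

## Roads not taken

**Alternative 1:** The cut is at the two C–phenyl bonds. In the forward step, methyl trans-3-(quinolin-8-ylcarbamoyl)cyclobutane-1-carboxylate A1 is treated with iodobenzene A2, Pd(OAc)2 and AgOAc. The amide directs palladation of the C2–H and C4–H bonds on its own face and each palladacycle is arylated, giving the diphenyl compound A3.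
- Merits: the ring is bought and not built, both phenyl groups enter in one operation and are cis to each other by design, and twofold methylene arylation of cyclobutane carboxamides is well precedented.
- Weak points: the phenyl groups end up cis to the amide carbon, so C3 must be epimerised later. The auxiliary amide, wedged between two cis aryl groups, is hard to cleave. Both carboxyl groups then need separate conversion into 2,4-dimethoxyphenyl ketones before reaching 19. Stoichiometric silver is consumed.
- Comparison: for making the ring with cis phenyl groups this road is shorter and rests on closer precedent than step 5. The chosen plan sets against it that no auxiliary has to be removed from a crowded position, that the C3 carbonyl arises by one oxidation with the right configuration, and that only cheap reagents are used.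

**Alternative 2:** The cut is through both resorcinol rings. In the forward step, the all-trans bis-ynone A4 reacts twice with 1,3-dimethoxy-1-(trimethylsilyloxy)buta-1,3-diene A5 in a Diels–Alder reaction. Loss of methanol and of the silyl group aromatises each adduct to give the bis(2-hydroxy-4-methoxybenzoyl) compound A6.
- Merits: the regiochemistry of the benzannulation is secure, the ortho hydroxyl groups appear unprotected, and only two methyl ethers remain to be cleaved.
- Weak points: A4 already contains the complete stereodefined cyclobutane, so the hard part of the problem is untouched and must first be solved by another route. The ynones are Michael acceptors next to epimerisable ring carbons. Two cycloaddition and aromatisation events replace what an aryllithium does in one step.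
- Comparison: this road is better only in sparing the ortho protecting groups and the benzylic oxidation. The chosen plan actually builds the ring and takes both aryl groups from commercial building blocks.

**Alternative 3:** The cut is at the two aryl–carbonyl bonds. In the forward step, cyclobutane-1,2,3,4-tetracarboxylic dianhydride A7 acylates two molecules of 1,3-dimethoxybenzene A8 at C4 under AlCl3, giving the diaroyl diacid A9.
- Merits: the ring and all four substituent carbons come from one cheap compound, and the arene regiochemistry is reliable. On step count to a 1,3-diaroyl cyclobutane this road is clearly shorter than the chosen one.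
- Weak points: each anhydride can open in either sense, so the 1,3-diaroyl product A9 competes with its 1,2-isomer. C2 and C4 then carry carboxylic acids and not phenyl groups. Two decarboxylative arylations on a crowded ring would be needed, passing through radicals at exactly the two centres that cannot be corrected afterwards. One aroyl carbon also has to be epimerised.
- Comparison: the chosen plan is longer, but it fixes the phenyl-bearing carbons stereospecifically by inversion and leaves only the epimerisable centres to thermodynamic control.

Key step: step 5

Assumption: 20 is taken as the achiral all-trans diastereomer that its SMILES encodes. Compounds 5, 10 and 18 are racemates written as one enantiomer. Compounds 6–8, 11–17, 19 and 20 are achiral, so a SMILES string with every stereodescriptor reversed denotes the same compound; 11 is written in the mirror orientation of 12–20.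

## Route

**Step 1**
Reactants: 1 dibenzoylmethane; 2 2,4-dimethoxybenzaldehyde
Product: 3 2-(2,4-dimethoxybenzylidene)-1,3-diphenylpropane-1,3-dione
Conditions: piperidine (cat.), AcOH (cat.), toluene, reflux, Dean–Stark
Reagents that add atoms: none
Why: Knoevenagel condensation: the enol of the diketone adds to the iminium-activated aldehyde and azeotropic removal of water drives the dehydration; the crowded adduct should resist a second Michael addition of 1, and with two identical acyl groups there is no alkene geometry to control.

**Step 2**
Reactants: 3 2-(2,4-dimethoxybenzylidene)-1,3-diphenylpropane-1,3-dione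
Product: 4 2-(2,4-dimethoxybenzyl)-1,3-diphenylpropane-1,3-dione
Conditions: H2 (1 atm), 10% Pd/C, EtOAc, rt
Reagents that add atoms: none
Why: Heterogeneous catalytic hydrogenation of an electron-poor conjugated C=C bond is much faster than reduction of aryl ketones or hydrogenolysis of aryl ethers under these mild conditions, so the reaction is stopped after one equivalent of hydrogen; the new sp3 carbon is not stereogenic.

**Step 3**
Reactants: 4 2-(2,4-dimethoxybenzyl)-1,3-diphenylpropane-1,3-dione
Product: 6 (1R,2s,3S)-2-(2,4-dimethoxybenzyl)-1,3-diphenylpropane-1,3-diol (meso syn,syn diol), via syn hydroxy ketone 5 (not isolated)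
Conditions: TiCl4, CH2Cl2, −30 °C; then BH3·pyridine, −78 °C; then H2O
Reagents that add atoms: none
Why: Chelation-controlled hydride reduction of a 1,3-diketone: TiCl4 ties both carbonyl oxygens into a six-membered chelate with the C2 benzyl group pseudo-axial, and BH3·pyridine delivers hydride to the first carbonyl on the face away from that group to give the titanium alkoxide of 5. The second carbonyl is reduced inside the new alkoxide chelate, again anti to the benzyl group, so both carbinol carbons end up syn to the benzyl group and to each other.

**Step 4**
Reactants: 6 (1R,2s,3S)-2-(2,4-dimethoxybenzyl)-1,3-diphenylpropane-1,3-diol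
Product: 8 all-cis 5-(2,4-dimethoxybenzyl)-4,6-diphenyl-1,3,2-dioxathiane 2,2-dioxide (meso cyclic sulfate), via cyclic sulfite 7 (not isolated)
Conditions: SOCl2, pyridine, CH2Cl2, 0 °C; then RuCl3·3H2O (cat.), NaIO4, MeCN/H2O, 0 °C
Reagents that add atoms: thionyl chloride (O=S(Cl)Cl); sodium periodate ([Na+].[O-]I(=O)(=O)=O)
Why: Two-stage cyclic sulfate synthesis: SOCl2 and pyridine close the six-membered cyclic sulfite, and catalytic RuO4 formed from RuCl3 and NaIO4 oxidises sulfur within minutes at 0 °C. No C–O bond is broken, so the three stereocentres of 6 are carried over unchanged; the short contact time and low ruthenium loading are chosen to spare the dimethoxyphenyl ring.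

**Step 5**
Reactants: 8 all-cis 5-(2,4-dimethoxybenzyl)-4,6-diphenyl-1,3,2-dioxathiane 2,2-dioxide; 9 dimethyl malonate
Product: 11 dimethyl 3-(2,4-dimethoxybenzyl)-2,4-diphenylcyclobutane-1,1-dicarboxylate (phenyl groups cis to each other; benzyl group trans to both), via ring-opened sodium sulfate monoester 10 (not isolated)
Conditions: NaH (2.2 equiv), DME, 0 °C to rt; then 80 °C
Reagents that add atoms: none
Why: Sodiomalonate attacks one of the two enantiotopic benzylic carbons of 8 by SN2 with inversion and opens the ring to the sulfate monoester 10; the remaining NaH deprotonates the now monosubstituted malonate, and on warming this carbanion displaces the sulfate at the second benzylic carbon, again with inversion. The closest known reaction type is the Perkin-type synthesis of cyclobutane-1,1-dicarboxylates from malonate and 1,3-dielectrophiles, together with double displacement on cyclic sulfates (cyclopropanes from 1,2-diol sulfates and malonate, four-membered heterocycles from 1,3-diol sulfates and amines or phosphines). The cyclobutane closes in the 4-exo-tet mode. The new stereocentres C2 and C4 are controlled by the configuration of 8: two inversions turn the all-cis sulfate into the ring with the phenyl groups cis to each other and trans to the benzyl group on C3, which is untouched, and either first attack leads to the same meso product. The step needs substitution to win over E2 elimination and over ionisation at both stages; the soft, weakly basic carbanion, benzylic acceleration of SN2, the ether solvent and the absence of an acidifying group on C3 all favour this. In the chair of 8 the phenyl groups are equatorial and the benzyl group axial, so only the C5 hydrogen lies in the path of the nucleophile behind each C–O bond. C-alkylation is secured in the closure because O-alkylation of a malonate would give a cyclic ketene acetal.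

**Step 6**
Reactants: 11 dimethyl 3-(2,4-dimethoxybenzyl)-2,4-diphenylcyclobutane-1,1-dicarboxylate
Product: 13 methyl 3-(2,4-dimethoxybenzyl)-2,4-diphenylcyclobutane-1-carboxylate (r-1,t-2,c-3,t-4; ester trans to both phenyl groups), via cis ester epimer 12 (not isolated)
Conditions: LiCl, H2O, DMSO, 150 °C; then NaOMe, MeOH, 65 °C
Reagents that add atoms: none
Why: Krapcho demethoxycarbonylation (chloride attacks an O-methyl group, the carboxylate loses CO2 and water protonates the ester enolate) gives both C1 epimers, the cis ester 12 being expected from protonation on the face away from the phenyl groups. NaOMe in methanol then equilibrates C1 through the ester enolate to 13, in which all four substituents are pseudo-equatorial.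

**Step 7**
Reactants: 13 methyl 3-(2,4-dimethoxybenzyl)-2,4-diphenylcyclobutane-1-carboxylate (all-trans)
Product: 14 3-(2,4-dimethoxybenzyl)-N-methoxy-N-methyl-2,4-diphenylcyclobutane-1-carboxamide (all-trans)
Conditions: MeNH(OMe)·HCl, iPrMgCl, THF, −20 to 0 °C; then aq. NH4Cl
Reagents that add atoms: N,O-dimethylhydroxylamine hydrochloride (CNOC.Cl)
Why: Direct conversion of an ester into a Weinreb amide by the chloromagnesium amide made from the amine hydrochloride and iPrMgCl; acyl substitution does not involve C1, whose configuration is kept.

**Step 8**
Reactants: 14 3-(2,4-dimethoxybenzyl)-N-methoxy-N-methyl-2,4-diphenylcyclobutane-1-carboxamide; 15 1-bromo-2,4-dimethoxybenzene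
Product: 17 [3-(2,4-dimethoxybenzyl)-2,4-diphenylcyclobutyl](2,4-dimethoxyphenyl)methanone (all-trans), via 2,4-dimethoxyphenyllithium 16 (not isolated)
Conditions: 15, n-BuLi, THF, −78 °C; then 14, −78 to 0 °C; then 1 M HCl
Reagents that add atoms: none
Why: Weinreb ketone synthesis: bromine–lithium exchange on 15 gives 16, which adds once to 14 to form a chelated tetrahedral intermediate that collapses to the ketone only on acidic work-up, so no tertiary alcohol should form. The benzyl group is inert to the aryllithium and C1 keeps its trans configuration.

**Step 9**
Reactants: 17 [3-(2,4-dimethoxybenzyl)-2,4-diphenylcyclobutyl](2,4-dimethoxyphenyl)methanone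
Product: 19 (2,4-diphenylcyclobutane-1,3-diyl)bis[(2,4-dimethoxyphenyl)methanone] (all-trans), via benzylic alcohol 18 (not isolated)
Conditions: DDQ (3 equiv), CH2Cl2/H2O (10:1), rt
Reagents that add atoms: water (O)
Why: DDQ benzylic oxidation: hydride abstraction from the methylene group ortho and para to methoxy groups gives a strongly stabilised benzylic cation, water adds to give 18, and a second hydride abstraction gives the ketone. The aroyl-substituted ring and the ring C–H bonds next to plain phenyl groups are too electron-poor to react, and C3 keeps the trans configuration set in step 5, which is also the thermodynamically favoured one.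

**Step 10**
Reactants: 19 (2,4-diphenylcyclobutane-1,3-diyl)bis[(2,4-dimethoxyphenyl)methanone]
Product: 20 (2,4-diphenylcyclobutane-1,3-diyl)bis[(2,4-dihydroxyphenyl)methanone] (r-1,t-2,c-3,t-4; CNP0398987.1)
Conditions: BBr3 (excess), CH2Cl2, −78 °C to rt; then H2O
Reagents that add atoms: none
Why: Cleavage of aryl methyl ethers by BBr3 (boron–oxygen complexation, then bromide attack on the methyl group); the ethers ortho to the ketones should fall first through chelation and excess reagent at room temperature removes the para ethers. The all-trans ring is the most stable diastereomer, so epimerisation is not a threat.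

## Compound list

1 | dibenzoylmethane (1,3-diphenylpropane-1,3-dione) | O=C(CC(=O)c1ccccc1)c1ccccc1 | starting material
2 | 2,4-dimethoxybenzaldehyde | COc1ccc(C=O)c(OC)c1 | starting material
3 | 2-(2,4-dimethoxybenzylidene)-1,3-diphenylpropane-1,3-dione | O=C(c1ccccc1)C(=Cc1ccc(OC)cc1OC)C(=O)c1ccccc1 | intermediate
4 | 2-(2,4-dimethoxybenzyl)-1,3-diphenylpropane-1,3-dione | O=C(c1ccccc1)C(Cc1ccc(OC)cc1OC)C(=O)c1ccccc1 | intermediate
5 | (2S*,3S*)-2-(2,4-dimethoxybenzyl)-3-hydroxy-1,3-diphenylpropan-1-one (syn; racemic; not isolated) | O=C(c1ccccc1)[C@@H](Cc1ccc(OC)cc1OC)[C@@H](c1ccccc1)O | intermediate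
6 | (1R,2s,3S)-2-(2,4-dimethoxybenzyl)-1,3-diphenylpropane-1,3-diol (meso; syn,syn) | O[C@@H](c1ccccc1)[C@@H](Cc1ccc(OC)cc1OC)[C@@H](c1ccccc1)O | intermediate
7 | all-cis 5-(2,4-dimethoxybenzyl)-4,6-diphenyl-1,3,2-dioxathiane 2-oxide (either configuration at sulfur; not isolated) | O=S1O[C@@H](c2ccccc2)[C@@H](Cc2ccc(OC)cc2OC)[C@@H](c2ccccc2)O1 | intermediate
8 | all-cis 5-(2,4-dimethoxybenzyl)-4,6-diphenyl-1,3,2-dioxathiane 2,2-dioxide (meso) | O=S1(=O)O[C@@H](c2ccccc2)[C@@H](Cc2ccc(OC)cc2OC)[C@@H](c2ccccc2)O1 | intermediate
9 | dimethyl malonate | COC(=O)CC(=O)OC | starting material
10 | sodium salt of dimethyl 2-[2-(2,4-dimethoxybenzyl)-1,3-diphenyl-3-(sulfonatooxy)propyl]malonate (malonyl-bearing carbon inverted relative to 8; racemic; not isolated) | [Na+].[O-]S(=O)(=O)O[C@@H](c1ccccc1)[C@@H](Cc1ccc(OC)cc1OC)[C@H](c1ccccc1)C(C(=O)OC)C(=O)OC | intermediate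
11 | dimethyl 3-(2,4-dimethoxybenzyl)-2,4-diphenylcyclobutane-1,1-dicarboxylate (phenyls cis to each other, trans to the benzyl group; meso) | COC(=O)C1(C(=O)OC)[C@@H](c2ccccc2)[C@H](Cc2ccc(OC)cc2OC)[C@H]1c1ccccc1 | intermediate
12 | methyl 3-(2,4-dimethoxybenzyl)-2,4-diphenylcyclobutane-1-carboxylate, ester cis to both phenyls (r-1,c-2,t-3,c-4; not isolated) | COC(=O)[C@@H]1[C@H](c2ccccc2)[C@@H](Cc2ccc(OC)cc2OC)[C@@H]1c1ccccc1 | intermediate
13 | methyl 3-(2,4-dimethoxybenzyl)-2,4-diphenylcyclobutane-1-carboxylate, ester trans to both phenyls (r-1,t-2,c-3,t-4) | COC(=O)[C@H]1[C@H](c2ccccc2)[C@@H](Cc2ccc(OC)cc2OC)[C@@H]1c1ccccc1 | intermediate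
14 | 3-(2,4-dimethoxybenzyl)-N-methoxy-N-methyl-2,4-diphenylcyclobutane-1-carboxamide (all-trans) | CON(C)C(=O)[C@H]1[C@H](c2ccccc2)[C@@H](Cc2ccc(OC)cc2OC)[C@@H]1c1ccccc1 | intermediate
15 | 1-bromo-2,4-dimethoxybenzene | COc1ccc(Br)c(OC)c1 | starting material
16 | 2,4-dimethoxyphenyllithium (not isolated) | [Li]c1ccc(OC)cc1OC | intermediate
17 | [3-(2,4-dimethoxybenzyl)-2,4-diphenylcyclobutyl](2,4-dimethoxyphenyl)methanone (all-trans) | O=C(c1ccc(OC)cc1OC)[C@H]1[C@H](c2ccccc2)[C@@H](Cc2ccc(OC)cc2OC)[C@@H]1c1ccccc1 | intermediate
18 | {3-[(2,4-dimethoxyphenyl)(hydroxy)methyl]-2,4-diphenylcyclobutyl}(2,4-dimethoxyphenyl)methanone (ring all-trans; racemic at the carbinol carbon; not isolated) | O=C(c1ccc(OC)cc1OC)[C@H]1[C@H](c2ccccc2)[C@@H](C(O)c2ccc(OC)cc2OC)[C@@H]1c1ccccc1 | intermediate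
19 | (2,4-diphenylcyclobutane-1,3-diyl)bis[(2,4-dimethoxyphenyl)methanone] (all-trans) | O=C(c1ccc(OC)cc1OC)[C@H]1[C@H](c2ccccc2)[C@@H](C(=O)c2ccc(OC)cc2OC)[C@@H]1c1ccccc1 | intermediate
20 | (2,4-diphenylcyclobutane-1,3-diyl)bis[(2,4-dihydroxyphenyl)methanone] (r-1,t-2,c-3,t-4; CNP0398987.1) | O=C(c1ccc(O)cc1O)[C@H]1[C@H](c2ccccc2)[C@@H](C(=O)c2ccc(O)cc2O)[C@@H]1c1ccccc1 | target

## Step count and least certain steps

Total: 10 steps. Longest linear sequence: 10 steps (1 to 20); the aryllithium 16 is made in the flask during step 8.

**Step 5 (key step).** Base-induced E2 elimination across a benzylic C–O bond and the C5–H may compete, in 8 or in 10. Ionisation of the benzylic sulfate monoester would lose the cis relation of the phenyl groups. The hindered, fully substituted malonate carbanion may also fail to close the four-membered ring, so that 10 is merely hydrolysed on work-up. The fallback sets out from 8 and uses the smaller and less basic anion of methyl cyanoacetate in the same double displacement. This should give methyl 1-cyano-3-(2,4-dimethoxybenzyl)-2,4-diphenylcyclobutane-1-carboxylate F1. Krapcho demethoxycarbonylation (LiCl, wet DMSO) and equilibration with KOt-Bu in t-BuOH would lead to all-trans 3-(2,4-dimethoxybenzyl)-2,4-diphenylcyclobutane-1-carbonitrile F2. Addition of 16 would give [3-(2,4-dimethoxybenzyl)-2,4-diphenylcyclobutyl](2,4-dimethoxyphenyl)methanimine F3, which aqueous HCl hydrolyses to 17, where the route is rejoined.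

**Step 3.** Poor facial selectivity in one of the two hydride transfers would give the chiral syn,anti diol or the other meso diol, because the chelate may not hold the benzyl group in one orientation. The fallback sets out from 2 and builds the triad by substrate-controlled steps. Claisen–Schmidt condensation with acetophenone (NaOH, EtOH) gives (E)-3-(2,4-dimethoxyphenyl)-1-phenylprop-2-en-1-one F4. Hydrogenation (H2, Pd/C) gives 3-(2,4-dimethoxyphenyl)-1-phenylpropan-1-one F5. The Z-boron enolate (Bu2BOTf, iPr2NEt) adds to benzaldehyde to give the syn hydroxy ketone 5, now isolated. Narasaka–Prasad reduction (Et2BOMe, NaBH4) returns to the route at 6.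

**Step 4.** Oxidative degradation of the electron-rich dimethoxyphenyl ring by RuO4 may compete with oxidation at sulfur, and substitution of a benzylic hydroxyl by chloride may occur during sulfite formation. The fallback sets out from 6 and transfers the sulfuryl group directly with NaH and 1,1'-sulfonyldiimidazole in THF. It returns at 8 without any oxidant and makes no new compound (F0).

**Step 6.** At 150 °C chloride may open the donor–acceptor cyclobutane at a benzylic ring carbon, or the ring may ionise reversibly, which would scramble C2 and C4. The fallback sets out from 11. Saponification (KOH, aqueous ethanol, reflux) gives 3-(2,4-dimethoxybenzyl)-2,4-diphenylcyclobutane-1,1-dicarboxylic acid F6. Decarboxylation in refluxing pyridine gives 3-(2,4-dimethoxybenzyl)-2,4-diphenylcyclobutane-1-carboxylic acid F7 as C1 epimers. Esterification (MeI, K2CO3, DMF) gives the mixture of 12 and 13, and the NaOMe equilibration returns to the route at 13.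

**Step 9.** The benzylic cation may be captured by the C1 ketone oxygen, which sits on the same ring face, or may fragment the four-membered ring. The oxidation may also stall at the alcohol stage. The fallback sets out from 17 and separates the two oxidation events. DDQ in acetic acid traps the cation as {3-[acetoxy(2,4-dimethoxyphenyl)methyl]-2,4-diphenylcyclobutyl}(2,4-dimethoxyphenyl)methanone F8, which resists further oxidation. Methanolysis (K2CO3, MeOH) gives 18, now isolated, and Dess–Martin periodinane returns to the route at 19.

## Further compounds

F1 | step 5 | methyl 1-cyano-3-(2,4-dimethoxybenzyl)-2,4-diphenylcyclobutane-1-carboxylate (phenyls cis, benzyl trans to both; both C1 epimers) | COC(=O)C1(C#N)[C@H](c2ccccc2)[C@@H](Cc2ccc(OC)cc2OC)[C@@H]1c1ccccc1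
F2 | step 5 | all-trans 3-(2,4-dimethoxybenzyl)-2,4-diphenylcyclobutane-1-carbonitrile | N#C[C@H]1[C@H](c2ccccc2)[C@@H](Cc2ccc(OC)cc2OC)[C@@H]1c1ccccc1
F3 | step 5 | [3-(2,4-dimethoxybenzyl)-2,4-diphenylcyclobutyl](2,4-dimethoxyphenyl)methanimine (all-trans) | N=C(c1ccc(OC)cc1OC)[C@H]1[C@H](c2ccccc2)[C@@H](Cc2ccc(OC)cc2OC)[C@@H]1c1ccccc1
F4 | step 3 | (E)-3-(2,4-dimethoxyphenyl)-1-phenylprop-2-en-1-one | O=C(/C=C/c1ccc(OC)cc1OC)c1ccccc1
F5 | step 3 | 3-(2,4-dimethoxyphenyl)-1-phenylpropan-1-one | O=C(CCc1ccc(OC)cc1OC)c1ccccc1
F0 | step 4 | none | none
F6 | step 6 | 3-(2,4-dimethoxybenzyl)-2,4-diphenylcyclobutane-1,1-dicarboxylic acid (phenyls cis, benzyl trans to both) | OC(=O)C1(C(=O)O)[C@H](c2ccccc2)[C@@H](Cc2ccc(OC)cc2OC)[C@@H]1c1ccccc1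
F7 | step 6 | 3-(2,4-dimethoxybenzyl)-2,4-diphenylcyclobutane-1-carboxylic acid (phenyls cis, benzyl trans to both; both C1 epimers) | OC(=O)C1[C@H](c2ccccc2)[C@@H](Cc2ccc(OC)cc2OC)[C@@H]1c1ccccc1
F8 | step 9 | {3-[acetoxy(2,4-dimethoxyphenyl)methyl]-2,4-diphenylcyclobutyl}(2,4-dimethoxyphenyl)methanone (ring all-trans; racemic at the acetoxy carbon) | O=C(c1ccc(OC)cc1OC)[C@H]1[C@H](c2ccccc2)[C@@H](C(OC(C)=O)c2ccc(OC)cc2OC)[C@@H]1c1ccccc1
A1 | alternative 1 | methyl trans-3-(quinolin-8-ylcarbamoyl)cyclobutane-1-carboxylate | COC(=O)[C@H]1C[C@H](C(=O)Nc2cccc3cccnc23)C1
A2 | alternative 1 | iodobenzene | Ic1ccccc1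
A3 | alternative 1 | methyl 2,4-diphenyl-3-(quinolin-8-ylcarbamoyl)cyclobutane-1-carboxylate (phenyls cis to the amide, trans to the ester) | COC(=O)[C@H]1[C@H](c2ccccc2)[C@H](C(=O)Nc2cccc3cccnc23)[C@@H]1c1ccccc1
A4 | alternative 2 | all-trans 1,1'-(2,4-diphenylcyclobutane-1,3-diyl)bis(prop-2-yn-1-one) | C#CC(=O)[C@H]1[C@H](c2ccccc2)[C@@H](C(=O)C#C)[C@@H]1c1ccccc1
A5 | alternative 2 | 1,3-dimethoxy-1-(trimethylsilyloxy)buta-1,3-diene | COC(=C)C=C(OC)O[Si](C)(C)C
A6 | alternative 2 | all-trans 1,3-bis(2-hydroxy-4-methoxybenzoyl)-2,4-diphenylcyclobutane | O=C(c1ccc(OC)cc1O)[C@H]1[C@H](c2ccccc2)[C@@H](C(=O)c2ccc(OC)cc2O)[C@@H]1c1ccccc1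
A7 | alternative 3 | cyclobutane-1,2,3,4-tetracarboxylic dianhydride (cis,trans,cis) | O=C1OC(=O)[C@@H]2[C@H]1[C@H]1C(=O)OC(=O)[C@@H]21
A8 | alternative 3 | 1,3-dimethoxybenzene | COc1cccc(OC)c1
A9 | alternative 3 | 2,4-bis(2,4-dimethoxybenzoyl)cyclobutane-1,3-dicarboxylic acid (cis,trans,cis) | O=C(c1ccc(OC)cc1OC)[C@H]1[C@@H](C(=O)O)[C@H](C(=O)c2ccc(OC)cc2OC)[C@@H]1C(=O)O
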